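The route rests on cutting ring A (C5–C6–C7–C8–C9–C10) at its ring-fusion bond C5–C10 and at the opposite bond C7–C8. Both are made in one thermal operation from a monocyclic ring B carbinol that carries a vinyl group on C10 and an (E)-silyloxyvinyl group on C5. An oxy-Cope shift joins C7 to C8 and opens the cyclohexenol to a ten-membered dienone; its C10 ketone and C5=C6 alkene then close both six-membered rings by a transannular carbonyl-ene reaction. The step exploits the 1,4-placement of C10 (later sp2) and oxygenated C7 across ring A; the C7 carbinol relays chirality to the quaternary C5.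

Key step: step 9

Remark on numbering: eremophilane locants are used for all bicyclic and macrocyclic compounds (ring B = C10, C1, C2, C3, C4, C5; ring A = C5 to C10; Me-14 on C5, Me-15 on C4; C11(=C13)–C12 on C7). Monocyclic ring B compounds carry their own ring numbering in the names.
Remark on the side chain: the side-chain stereocentre is R as drawn, so (R)-2-methylbutan-1-ol is taken as the purchasable chiral source.
Remark on C8 and C10: the configurations at C10 (13 to 23) and C8 (18 to 22) are inconsequential, because both carbons become sp2 in step 13.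

Step 1
Reactants: 1 2-iodocyclohex-2-en-1-one; 2 allyltributylstannane
Product: 3 2-allylcyclohex-2-en-1-one
Conditions: Pd2(dba)3 (cat., zerovalent palladium), AsPh3, CuI (cat.), NMP, 50 °C
Reagents that add atoms: none
Why: Stille coupling of an α-iodoenone with an allylstannane (AsPh3/CuI acceleration) should proceed under mild conditions that leave the enone untouched; no stereocentre is formed.

Step 2
Reactants: 3
Product: 5 (2R,3R)-2-allyl-2,3-dimethylcyclohexan-1-one, via bromomagnesium enolate 4 (not isolated)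
Conditions: MeMgBr, CuBr·SMe2 (cat.), 1-[2-(diphenylphosphino)ferrocenyl]ethyldicyclohexylphosphine (one enantiomer, cat.), t-BuOMe, −75 °C; then MeI, DMPU, −75 → 0 °C
Reagents that add atoms: methylmagnesium bromide C[Mg]Br; iodomethane CI
Why: Copper-catalysed asymmetric conjugate addition sets C4 (the ligand enantiomer is chosen to give R), and alkylation of the regiodefined magnesium enolate with MeI anti to the new C4 methyl places the allyl group cis to Me-15, the C5 configuration that the later relay needs.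

Step 3
Reactants: 5
Product: 6 (5R,6R)-6-allyl-5,6-dimethylcyclohex-2-en-1-one
Conditions: IBX (2-iodoxybenzoic acid), DMSO/toluene, 70 °C
Reagents that add atoms: none
Why: IBX dehydrogenation of a ketone can only go through the single enolisable α-position (C1), since C5 is quaternary, and should give the C1=C2 enone without touching the stereocentres.

Step 4
Reactants: 6
Product: 8 (4S,5S,6R)-6-allyl-4-hydroxy-5,6-dimethylcyclohex-2-en-1-one, via silyl dienol ether 7 (not isolated)
Conditions: TMSOTf, Et3N, CH2Cl2, 0 °C; then mCPBA, CH2Cl2, −20 °C; then 1 M HCl (aq), THF, 0 °C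
Reagents that add atoms: 3-chloroperoxybenzoic acid OOC(=O)c1cccc(Cl)c1; trimethylsilyl triflate C[Si](C)(C)OS(=O)(=O)C(F)(F)F (its silyl group appears only in 7)
Why: Vinylogous Rubottom oxidation: γ-enolisation (no α′-hydrogen exists) gives the linear silyl dienol ether, and the peracid should attack its terminal C3 position from the face anti to Me-15 and the allyl group, so the new C3–O bond is trans to Me-15.

Step 5
Reactants: 8
Product: 9 (4S,5S,6R)-6-allyl-4-(tert-butyldimethylsilyloxy)-5,6-dimethylcyclohex-2-en-1-one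
Conditions: TBSCl, imidazole, DMF, rt
Reagents that add atoms: tert-butyldimethylsilyl chloride CC(C)(C)[Si](C)(C)Cl
Why: Standard silylation of a secondary allylic alcohol gives a protecting group that should survive every step up to step 14.

Step 6
Reactants: 9
Product: 11 2-[(1R,5S,6S)-5-(tert-butyldimethylsilyloxy)-1,6-dimethyl-2-oxocyclohex-3-en-1-yl]acetaldehyde, via diol 10 (not isolated)
Conditions: OsO4 (cat.), NaIO4, 2,6-lutidine, dioxane/H2O, rt
Reagents that add atoms: osmium tetroxide O=[Os](=O)(=O)=O (catalytic oxygen carrier); sodium periodate [Na+].[O-]I(=O)(=O)=O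
Why: Lemieux–Johnson cleavage should take the electron-rich terminal alkene much faster than the hindered, electron-poor enone alkene, delivering C7 as an aldehyde.

Step 7
Reactants: 11
Product: 12 (4S,5S,6R)-4-(tert-butyldimethylsilyloxy)-5,6-dimethyl-6-[(E)-2-(triethylsilyloxy)ethenyl]cyclohex-2-en-1-one
Conditions: TESCl, then KN(SiMe3)2 (internal quench), THF, −78 °C
Reagents that add atoms: chlorotriethylsilane CC[Si](Cl)(CC)CC
Why: Kinetic enolisation of the aldehyde by the hindered amide through an Ireland-type chair transition state, reinforced by the bulk of the quaternary C5, should place C5 trans to oxygen and give the (E)-enol silane, whose geometry later decides the C5 configuration.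

Step 8
Reactants: 12
Product: 13 (1S,4S,5S,6R)-4-(tert-butyldimethylsilyloxy)-1-ethenyl-5,6-dimethyl-6-[(E)-2-(triethylsilyloxy)ethenyl]cyclohex-2-en-1-ol
Conditions: CH2=CHMgBr, THF, −78 → 0 °C; then H2O (pH 7 buffer)
Reagents that add atoms: vinylmagnesium bromide C=C[Mg]Br
Why: Grignard 1,2-addition to the non-enolisable enone carbonyl is expected anti to the axial alkenyl group on C5; the other C10 epimer is an equally competent substrate because C10 becomes a ketone in step 9.

Step 9
Reactants: 13
Product: 17 (3S,4S,5S,10R)-3-(tert-butyldimethylsilyloxy)-10-hydroxy-11,12,13-trinoreremophil-1-en-7-one, via macrocyclic enol 14 (not isolated), via cyclodecadienone 15 (not isolated), via triethylsilyl enol ether 16 (not isolated)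
Conditions: DBU (0.5 equiv), toluene, 200 °C (microwave, sealed); then K2CO3, MeOH, 0 °C
Reagents that add atoms: none
Why: A thermal oxy-Cope [3,3] shift of the 3-hydroxy-1,5-diene C8=C9–C10(OH)–C5–C6=C7 through a chair transition state forms C7–C8, cleaves the old C5–C10 bond and gives enol 14, which DBU tautomerises to dienone 15; its C10 ketone then adds to C5 of the C5=C6 alkene in a transannular carbonyl-ene reaction with transfer of H-7 to oxygen, forming C5–C10 and enol silane 16, which methanolysis converts into 17. The closest known reaction is the tandem oxy-Cope/transannular ene reaction of 1,2-divinylcyclohexanols to decalin tertiary alcohols. C7–C8 is the ring-expanding sigmatropic bond (six-centre chair), and the C5–C10 bond closes rings A and B at once, 6-exo-trig at the carbonyl for both, through a bicyclo[2.2.2]-like six-centre ene transition state. The quaternary C5 is set by a chirality relay: the shift turns the C5 stereocentre of 13 and the E geometry of the enol ether into the C7 carbinol stereocentre, and the suprafacial ene step must bond C10 to the face of C5 from which H-7 leaves, which for the E isomer is the face opposite to the original bond, so Me-14 ends cis to Me-15 in a chair-like ring B with C3–OTBS and Me-15 equatorial, while C10 (OH trans to Me-14 from the E-alkene) is erased later. The step needs the exocyclic dialkenyl pair and not the ring alkene C1=C2 to enter the shift (the ring alkene would require a strained boat-like bicyclic transition state), a geometrically pure (E)-enol ether, and ene closure that outruns retro-ene fragmentation of the carbinol, which fast DBU-mediated ketonisation should secure.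

Step 10
Reactants: 17
Product: 18 (3S,4S,5S,10R)-3-(tert-butyldimethylsilyloxy)-8,10-dihydroxy-11,12,13-trinoreremophil-1-en-7-one (C8 epimers)
Conditions: NaN(SiMe3)2 (2.3 equiv), THF, −78 °C; then 2-(phenylsulfonyl)-3-phenyloxaziridine; then AcOH
Reagents that add atoms: 2-(phenylsulfonyl)-3-phenyloxaziridine O=S(=O)(c1ccccc1)N1OC1c1ccccc1
Why: Kinetic enolisation should occur at C8, away from the neopentyl C6 next to quaternary C5, and Davis oxidation of the sodium enolate installs the C8 oxygen; the C8 configuration is irrelevant.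

Step 11
Reactants: 18; 19 2-bromoprop-2-en-1-ol
Product: 21 (3S,4S,5S,7S,10R)-3-(tert-butyldimethylsilyloxy)eremophila-1,11(13)-diene-7,8,10,12-tetrol (C8 epimers), via dilithio reagent 20 (not isolated)
Conditions: 19, t-BuLi (3 equiv), Et2O, −78 → 0 °C; 18 pretreated with LiN(SiMe3)2 (2.2 equiv), THF, −78 → −20 °C; then H2O
Reagents that add atoms: none
Why: 1,2-addition of the O,2-dilithio derivative of allyl alcohol (Corey reagent) to the C7 ketone: the axial Me-14, 1,3-diaxial to the axial trajectory, should force equatorial attack from the face anti to Me-14, so C11 ends trans and the 7-OH cis to Me-14 (7S).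

Step 12
Reactants: 21
Product: 22 (3S,4S,5S,7S,10R)-12-acetoxy-3-(tert-butyldimethylsilyloxy)eremophila-1,11(13)-diene-7,8,10-triol (C8 epimers)
Conditions: Ac2O (1.1 equiv), pyridine, CH2Cl2, −20 °C
Reagents that add atoms: acetic anhydride CC(=O)OC(C)=O
Why: Selective acetylation should take the primary allylic hydroxyl in preference to the hindered secondary C8–OH and the two tertiary alcohols.

Step 13
Reactants: 22
Product: 24 (3S,4S,5S,7S)-12-acetoxy-3-(tert-butyldimethylsilyloxy)-7-hydroxyeremophila-1,9,11(13)-trien-8-one, via β-hydroxy ketone 23 (not isolated)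
Conditions: Dess–Martin periodinane, pyridine, CH2Cl2, 0 °C → rt; then p-TsOH·H2O (cat.), CH2Cl2, rt
Reagents that add atoms: none
Why: Dess–Martin oxidation of the only secondary alcohol gives the C8 ketone, and acid-catalysed dehydration of the tertiary, allylic β-hydroxy ketone (proton loss from C9) should give the conjugated C9=C10–C1=C2 dienone, while the 7-OH, α to the carbonyl, does not ionise.

Step 14
Reactants: 24
Product: 25 (3S,4S,5S,7S)-12-acetoxy-3,7-dihydroxyeremophila-1,9,11(13)-trien-8-one
Conditions: HF·pyridine, pyridine/THF, 0 °C → rt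
Reagents that add atoms: none
Why: Buffered fluoride desilylation should remove the allylic TBS ether without touching the acetate, the α-ketol or the dienone.

Step 15
Reactants: 26 (R)-2-methylbutan-1-ol; 27 2-(triphenylphosphoranylidene)propanal
Product: 29 (2E,4R)-2,4-dimethylhex-2-enal, via (R)-2-methylbutanal 28 (not isolated)
Conditions: TEMPO (cat.), PhI(OAc)2, CH2Cl2, rt; then 27, toluene, 80 °C
Reagents that add atoms: none
Why: TEMPO/PhI(OAc)2 oxidation followed without isolation by Wittig olefination with the stabilised ylide should give the E-enal and preserve the α-stereocentre of the sensitive aldehyde.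

Step 16
Reactants: 29; 30 diethylphosphonoacetic acid
Product: 31 (2E,4E,6R)-4,6-dimethylocta-2,4-dienoic acid
Conditions: 30, n-BuLi (2 equiv), THF, −78 → 0 °C; then 29, 0 °C → rt; then 1 M HCl
Reagents that add atoms: none
Why: Horner–Wadsworth–Emmons olefination with the dianion of the phosphonoacetic acid should give the (E)-configured dienoic acid directly.

Step 17
Reactants: 25; 31
Product: 33 (3S,4S,5S,7S)-12-acetoxy-7-hydroxy-8-oxoeremophila-1,9,11(13)-trien-3-yl (2E,4E,6R)-4,6-dimethylocta-2,4-dienoate, via mixed anhydride 32 (not isolated)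
Conditions: 31, 2,4,6-trichlorobenzoyl chloride, Et3N, toluene, rt; then 25, DMAP, rt → 40 °C
Reagents that add atoms: 2,4,6-trichlorobenzoyl chloride O=C(Cl)c1c(Cl)cc(Cl)cc1Cl (its atoms appear only in 32)
Why: Yamaguchi esterification should acylate the secondary allylic C3–OH only, since the tertiary 7-OH is inert, and no stereocentre is affected.

Compound list
1 | 2-iodocyclohex-2-en-1-one | O=C1CCCC=C1I | starting material
2 | allyltributylstannane | C=CC[Sn](CCCC)(CCCC)CCCC | starting material
3 | 2-allylcyclohex-2-en-1-one | C=CCC1=CCCCC1=O | intermediate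
4 | bromomagnesium (3R)-2-allyl-3-methylcyclohex-1-en-1-olate | C=CCC1=C(O[Mg]Br)CCC[C@H]1C | intermediate
5 | (2R,3R)-2-allyl-2,3-dimethylcyclohexan-1-one (allyl cis to the 3-methyl) | C=CC[C@]1(C)[C@H](C)CCCC1=O | intermediate
6 | (5R,6R)-6-allyl-5,6-dimethylcyclohex-2-en-1-one | C=CC[C@]1(C)[C@H](C)CC=CC1=O | intermediate
7 | [(5R,6R)-6-allyl-5,6-dimethylcyclohexa-1,3-dien-1-yl]oxy(trimethyl)silane | C=CC[C@]1(C)[C@H](C)C=CC=C1O[Si](C)(C)C | intermediate
8 | (4S,5S,6R)-6-allyl-4-hydroxy-5,6-dimethylcyclohex-2-en-1-one (OH trans to the 5-methyl) | C=CC[C@]1(C)[C@H](C)[C@@H](O)C=CC1=O | intermediate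
9 | (4S,5S,6R)-6-allyl-4-(tert-butyldimethylsilyloxy)-5,6-dimethylcyclohex-2-en-1-one | C=CC[C@]1(C)[C@H](C)[C@@H](O[Si](C)(C)C(C)(C)C)C=CC1=O | intermediate
10 | (4S,5S,6R)-4-(tert-butyldimethylsilyloxy)-6-(2,3-dihydroxypropyl)-5,6-dimethylcyclohex-2-en-1-one (side-chain carbinol epimers) | OCC(O)C[C@]1(C)[C@H](C)[C@@H](O[Si](C)(C)C(C)(C)C)C=CC1=O | intermediate
11 | 2-[(1R,5S,6S)-5-(tert-butyldimethylsilyloxy)-1,6-dimethyl-2-oxocyclohex-3-en-1-yl]acetaldehyde | O=CC[C@]1(C)[C@H](C)[C@@H](O[Si](C)(C)C(C)(C)C)C=CC1=O | intermediate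
12 | (4S,5S,6R)-4-(tert-butyldimethylsilyloxy)-5,6-dimethyl-6-[(E)-2-(triethylsilyloxy)ethenyl]cyclohex-2-en-1-one | CC[Si](CC)(CC)O/C=C/[C@]1(C)[C@H](C)[C@@H](O[Si](C)(C)C(C)(C)C)C=CC1=O | intermediate
13 | (1S,4S,5S,6R)-4-(tert-butyldimethylsilyloxy)-1-ethenyl-5,6-dimethyl-6-[(E)-2-(triethylsilyloxy)ethenyl]cyclohex-2-en-1-ol | C=C[C@]1(O)C=C[C@H](O[Si](C)(C)C(C)(C)C)[C@@H](C)[C@@]1(C)/C=C/O[Si](CC)(CC)CC | intermediate
14 | (1Z,5E,9Z,3S,4S,7S)-3-(tert-butyldimethylsilyloxy)-4,5-dimethyl-7-(triethylsilyloxy)cyclodeca-1,5,9-trien-10-ol (eremophilane locants; enol of 15) | O/C1=C\C[C@H](O[Si](CC)(CC)CC)/C=C(C)/[C@H](C)[C@@H](O[Si](C)(C)C(C)(C)C)/C=C\1 | intermediate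
15 | (1Z,5E,3S,4S,7S)-3-(tert-butyldimethylsilyloxy)-4,5-dimethyl-7-(triethylsilyloxy)cyclodeca-1,5-dien-10-one (eremophilane locants) | O=C1CC[C@H](O[Si](CC)(CC)CC)/C=C(C)/[C@H](C)[C@@H](O[Si](C)(C)C(C)(C)C)/C=C\1 | intermediate
16 | (3S,4S,5R,10R)-3-(tert-butyldimethylsilyloxy)-7-(triethylsilyloxy)-11,12,13-trinoreremophila-1,6-dien-10-ol (Me-14 cis to Me-15; 10-OH trans to Me-14) | C[C@@]12C=C(O[Si](CC)(CC)CC)CC[C@@]1(O)C=C[C@H](O[Si](C)(C)C(C)(C)C)[C@H]2C | intermediate
17 | (3S,4S,5S,10R)-3-(tert-butyldimethylsilyloxy)-10-hydroxy-11,12,13-trinoreremophil-1-en-7-one | C[C@@]12CC(=O)CC[C@@]1(O)C=C[C@H](O[Si](C)(C)C(C)(C)C)[C@H]2C | intermediate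
18 | (3S,4S,5S,10R)-3-(tert-butyldimethylsilyloxy)-8,10-dihydroxy-11,12,13-trinoreremophil-1-en-7-one (C8 epimers) | C[C@@]12CC(=O)C(O)C[C@@]1(O)C=C[C@H](O[Si](C)(C)C(C)(C)C)[C@H]2C | intermediate
19 | 2-bromoprop-2-en-1-ol | C=C(Br)CO | starting material
20 | lithium 2-lithioprop-2-en-1-olate | [Li]OCC([Li])=C | intermediate
21 | (3S,4S,5S,7S,10R)-3-(tert-butyldimethylsilyloxy)eremophila-1,11(13)-diene-7,8,10,12-tetrol (C8 epimers; 7-OH cis to Me-14) | C=C(CO)[C@@]1(O)C[C@]2(C)[C@@](O)(CC1O)C=C[C@H](O[Si](C)(C)C(C)(C)C)[C@H]2C | intermediate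
22 | (3S,4S,5S,7S,10R)-12-acetoxy-3-(tert-butyldimethylsilyloxy)eremophila-1,11(13)-diene-7,8,10-triol (C8 epimers) | C=C(COC(C)=O)[C@@]1(O)C[C@]2(C)[C@@](O)(CC1O)C=C[C@H](O[Si](C)(C)C(C)(C)C)[C@H]2C | intermediate
23 | (3S,4S,5S,7S,10R)-12-acetoxy-3-(tert-butyldimethylsilyloxy)-7,10-dihydroxyeremophila-1,11(13)-dien-8-one | C=C(COC(C)=O)[C@@]1(O)C[C@]2(C)[C@@](O)(CC1=O)C=C[C@H](O[Si](C)(C)C(C)(C)C)[C@H]2C | intermediate
24 | (3S,4S,5S,7S)-12-acetoxy-3-(tert-butyldimethylsilyloxy)-7-hydroxyeremophila-1,9,11(13)-trien-8-one | C=C(COC(C)=O)[C@@]1(O)C[C@]2(C)C(=CC1=O)C=C[C@H](O[Si](C)(C)C(C)(C)C)[C@H]2C | intermediate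
25 | (3S,4S,5S,7S)-12-acetoxy-3,7-dihydroxyeremophila-1,9,11(13)-trien-8-one | C=C(COC(C)=O)[C@@]1(O)C[C@]2(C)C(=CC1=O)C=C[C@H](O)[C@H]2C | intermediate
26 | (R)-2-methylbutan-1-ol | CC[C@@H](C)CO | starting material
27 | 2-(triphenylphosphoranylidene)propanal | CC(C=O)=P(c1ccccc1)(c1ccccc1)c1ccccc1 | starting material
28 | (R)-2-methylbutanal | CC[C@@H](C)C=O | intermediate
29 | (2E,4R)-2,4-dimethylhex-2-enal | CC[C@@H](C)/C=C(C)/C=O | intermediate
30 | diethylphosphonoacetic acid | CCOP(=O)(CC(=O)O)OCC | starting material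
31 | (2E,4E,6R)-4,6-dimethylocta-2,4-dienoic acid | CC[C@@H](C)/C=C(C)/C=C/C(=O)O | intermediate
32 | (2E,4E,6R)-4,6-dimethylocta-2,4-dienoic 2,4,6-trichlorobenzoic anhydride | CC[C@@H](C)/C=C(C)/C=C/C(=O)OC(=O)c1c(Cl)cc(Cl)cc1Cl | intermediate
33 | (3S,4S,5S,7S)-12-acetoxy-7-hydroxy-8-oxoeremophila-1,9,11(13)-trien-3-yl (2E,4E,6R)-4,6-dimethylocta-2,4-dienoate (CNP0160850.1) | C=C(COC(C)=O)[C@@]1(O)C[C@]2(C)C(=CC1=O)C=C[C@H](OC(=O)/C=C/C(C)=C/[C@H](C)CC)[C@H]2C | target

Total step count: 17. Longest linear sequence: 15 (steps 1 to 14 and step 17).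

Steps most likely to fail

Step 9. What may go wrong: retro-ene fragmentation of the tertiary homoallylic carbinol at 200 °C, sluggish ene closure onto the conjugated C10 ketone, or leakage through boat-like pathways that erodes the C5 relay. The fallback separates the two events and activates each one on its own. Starting from 13, anion-accelerated oxy-Cope rearrangement (KH, 18-crown-6, THF, 0 °C, buffered quench) would give the isolable cyclodecadienone 15. A Lewis-acid-promoted transannular carbonyl-ene reaction (Me2AlCl, CH2Cl2, −78 → 0 °C) would then give 16, and K2CO3/MeOH returns to the route at 17. No new compound is needed.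

Step 7. What may go wrong: partial formation of the (Z)-enol silane, which would relay to the C5 epimer in step 9. The fallback replaces the silyl enol ether by an enamine, whose E geometry is thermodynamically fixed. Starting from 11, condensation with morpholine (K2CO3, CH2Cl2, 0 °C) would give the (E)-enamine F1. Vinylmagnesium bromide addition would give the carbinol F2. Heating as in step 9 would pass through the macrocyclic enol F3 and the aminocyclodecadienone F4 to the enamine-decalinol F5. Hydrolysis (aqueous AcOH/NaOAc) returns to the route at 17.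

Step 11. What may go wrong: enolisation or α-ketol isomerisation of 18 by the strongly basic dilithio reagent, low conversion at the hindered ketone, or loss of facial control through the C8 alkoxide. The fallback uses a less basic organocerium reagent on a protected ketol and adds the C12 oxygen afterwards. Starting from 18, bis-silylation (TMSOTf, 2,6-lutidine) would give the bis-TMS ketol F6. Isopropenylmagnesium bromide/CeCl3 (THF, −78 °C) would add anti to Me-14 to give the isopropenyl carbinol F7. SeO2 (cat.)/t-BuOOH allylic hydroxylation of the isopropenyl methyl would give the allylic alcohol F8. Citric acid/MeOH removes the TMS groups and returns to the route at 21.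

Further compounds
F0 | step 9 | none | none
F1 | step 7 | (4S,5S,6R)-4-(tert-butyldimethylsilyloxy)-5,6-dimethyl-6-[(E)-2-(morpholin-4-yl)ethenyl]cyclohex-2-en-1-one | O=C1C=C[C@H](O[Si](C)(C)C(C)(C)C)[C@@H](C)[C@@]1(C)/C=C/N1CCOCC1
F2 | step 7 | 4-(tert-butyldimethylsilyloxy)-1-ethenyl-5,6-dimethyl-6-[(E)-2-(morpholin-4-yl)ethenyl]cyclohex-2-en-1-ol (configuration as in 13) | C=C[C@]1(O)C=C[C@H](O[Si](C)(C)C(C)(C)C)[C@@H](C)[C@@]1(C)/C=C/N1CCOCC1
F3 | step 7 | (1Z,5E,9Z)-3-(tert-butyldimethylsilyloxy)-4,5-dimethyl-7-(morpholin-4-yl)cyclodeca-1,5,9-trien-10-ol (eremophilane locants; configuration as in 14) | O/C1=C\C[C@H](N2CCOCC2)/C=C(C)/[C@H](C)[C@@H](O[Si](C)(C)C(C)(C)C)/C=C\1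
F4 | step 7 | (1Z,5E)-3-(tert-butyldimethylsilyloxy)-4,5-dimethyl-7-(morpholin-4-yl)cyclodeca-1,5-dien-10-one (eremophilane locants; configuration as in 15) | O=C1CC[C@H](N2CCOCC2)/C=C(C)/[C@H](C)[C@@H](O[Si](C)(C)C(C)(C)C)/C=C\1
F5 | step 7 | 3-(tert-butyldimethylsilyloxy)-7-(morpholin-4-yl)-11,12,13-trinoreremophila-1,6-dien-10-ol (configuration as in 16) | C[C@@]12C=C(N3CCOCC3)CC[C@@]1(O)C=C[C@H](O[Si](C)(C)C(C)(C)C)[C@H]2C
F6 | step 11 | (3S,4S,5S,10R)-3-(tert-butyldimethylsilyloxy)-8,10-bis(trimethylsilyloxy)-11,12,13-trinoreremophil-1-en-7-one (C8 epimers) | C[C@@]12CC(=O)C(O[Si](C)(C)C)C[C@@]1(O[Si](C)(C)C)C=C[C@H](O[Si](C)(C)C(C)(C)C)[C@H]2C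
F7 | step 11 | (3S,4S,5S,7S,10R)-3-(tert-butyldimethylsilyloxy)-8,10-bis(trimethylsilyloxy)eremophila-1,11(13)-dien-7-ol (C8 epimers) | C=C(C)[C@@]1(O)C[C@]2(C)[C@@](O[Si](C)(C)C)(CC1O[Si](C)(C)C)C=C[C@H](O[Si](C)(C)C(C)(C)C)[C@H]2C
F8 | step 11 | (3S,4S,5S,7S,10R)-3-(tert-butyldimethylsilyloxy)-8,10-bis(trimethylsilyloxy)eremophila-1,11(13)-diene-7,12-diol (C8 epimers) | C=C(CO)[C@@]1(O)C[C@]2(C)[C@@](O[Si](C)(C)C)(CC1O[Si](C)(C)C)C=C[C@H](O[Si](C)(C)C(C)(C)C)[C@H]2C
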